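- Electrophile goes slowly in these flasks. It is fed over 2.0 min into nucleophile and free base, and in the beta run what stood at the end of the feed then fell with an average decay constant of 0.102 min⁻¹. I read from this an after-feed half-life of 6.77 min, the time in which electrophile present after the feed halves, taken as one average over the beta run up to 15.0 min with nucleophile at 2.5 equiv. It is longer than the feed.

| flask | electrophile | nucleophile | free base | remark | time |
|---|---|---|---|---|---|
| zeta | 0.090 M (fed, over 2.0 min) | 2.5 equiv | 0.56 equiv | run made earlier |  |
| beta | 0.090 M (fed, over 2.0 min) | 2.5 equiv | 0.99 equiv | run made earlier |  |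
| birch | 0.090 M (fed, over 2.0 min) | 2.50 equiv | 1.00 equiv |  | 15 min |
| alder | 0.090 M (fed, over 2.0 min) | 2.50 equiv | 1.50 equiv |  | 15 min |

- zeta (time / min: electrophile / %, target / %): 2.00: 88.9, 11.2; 4.00: 70.4, 29.1; 6.00: 56.8, 41.6; 8.00: 47.0, 51.5; 10.0: 39.8, 58.5; 12.0: 33.0, 63.7; 15.0: 25.9, 69.8
- beta (time / min: electrophile / %, target / %): 1.33: 62.3, 5.4; 2.00: 89.0, 11.0; 3.00: 79.6, 20.3; 4.00: 71.4, 28.7; 6.00: 56.8, 41.6; 10.0: 38.5, 58.1; 15.0: 23.5, 71.9

(scatter of a reading: 0.5 percentage points)

- percentages count the whole charge, also what has not yet gone in

- part of the electrophile that has reacted at the end, birch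
- part of the electrophile that has reacted at the end, alder
- what raising the equivalents of free base from its lowest to its highest value here does to the part of the electrophile that has reacted (changes below 5 percentage points count as none) (it falls / no change / it rises)

- My zero of the scale was that free base does nothing, so zeta and beta should read alike. At 6.00 min they did, and at 15.0 min zeta stood 2.4 percentage points above beta, less than the 5 points that counts.
- Birch and alder hold more free base than beta, so I gave both beta's half-life. Whoever comes at 15 min will find 1.92 half-lives gone since the feed and 76.5 % reacted in each flask.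
- I advised against adding free base for speed, since the gap between zeta and beta stayed below 5 points.
- The forecast gave 76.3 % for birch and 76.3 % for alder, with no change, holding that “free base is not in the rate law”.
- The flasks gave 75.7 % for birch and 75.8 % for alder, a change of 0.15 points, so the trend was no change. Both were unfinished at that time, with 24.3 % and 24.2 % electrophile left.

    electrophile + nucleophile → acid set free + target (k = 0.540 M⁻¹ min⁻¹)
    nucleophile + acid set free ⇌ protonated nucleophile, settled at all times (K = 2200 M⁻¹)
    acid set free + free base ⇌ salt of the base, settled at all times (K = 2.40 × 10⁵ M⁻¹)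
    target → over-reaction product (k = 1.30 × 10⁻⁴ min⁻¹)
    electrophile + target → side product (k = 0.0860 M⁻¹ min⁻¹)

- In alder, the half-life of electrophile by the step to target at 5.16 min was 6.7 min, against my average of 6.77 min. For the neighbouring flask, alder with 6.20 equiv of nucleophile in place of 2.50 equiv, I shortened the half-life in proportion to the charge, to 2.73 min. That makes 4.76 half-lives after the feed and, starting from beta's 89.0 % at the end of the feed, 3.28 % electrophile. The neighbouring flask held 2.36 % electrophile at 15 min, with 97.6 % reacted.

The runs are simulated from invented constants.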